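**Assumptions:** The target has no stereocentres, so no enantioselective step is needed. Ring A is 2-hydroxy-3-(hydroxymethyl)-4-methoxy-6-methylbenzoyl. Ring B is 2,4-dihydroxy-3,6-dimethylbenzoic acid (β-orcinol carboxylic acid), esterified at its 4-OH. Orsellinic acid and methyl 2,4-dihydroxy-3,6-dimethylbenzoate (atraric acid) are taken as commercial.

## Retrosynthesis
1. Cleave the depside ester to give ring-A acid **6** and ring-B phenol **9**. Both aromatic rings are commercial, so no arene is built. The only new ring is the acetonide.
2. Ring-A acid 6 has its 2-OH and CH2OH locked as a 2,2-dimethyl-4H-1,3-benzodioxine. This is removed last under mild acid, avoiding hydrogenolysis of the electron-rich benzylic C–O bond. The CH2OH comes from ortho-hydroxymethylation of allyl everninate at C3, directed by the 2-OH.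
3. Allyl everninate comes from orsellinic acid by carboxylate allylation and selective 4-O-methylation.
4. Ring B is atraric acid converted to its free acid, then the allyl ester. Both carboxyls are allyl esters so they can be removed neutrally with Pd(0).

## Route

**Step 1**
Reactants: **1** orsellinic acid
Product: **2** allyl orsellinate
Conditions: allyl bromide, NaHCO3, DMF, rt→40 °C
Reagents that add atoms: allyl bromide, C=CCBr
Why: NaHCO3 deprotonates only the carboxylic acid, and the phenols stay protonated, so SN2 O-allylation gives the ester selectively (carboxylate alkylation).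

**Step 2**
Reactants: **2**
Product: **3** allyl 2-hydroxy-4-methoxy-6-methylbenzoate (allyl everninate)
Conditions: MeI (1.05 equiv), K2CO3, acetone, rt→40 °C
Reagents that add atoms: iodomethane, CI
Why: the 2-OH is chelated to the ester carbonyl and the 4-OH is more acidic and free, so Williamson O-methylation occurs at C4-OH only.

**Step 3**
Reactants: **3**, paraformaldehyde
Product: **4** allyl 2-hydroxy-3-(hydroxymethyl)-4-methoxy-6-methylbenzoate
Conditions: (CH2O)n, PhB(OH)2, EtCO2H (cat.), toluene, reflux (Dean–Stark); then 30% H2O2, THF, 0 °C
Reagents that add atoms: formaldehyde (from paraformaldehyde), C=O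
Why: the phenylboronate templates formaldehyde delivery to the ortho carbon of the free 2-OH (Casiraghi-type ortho-hydroxymethylation). C3 is the only free ortho position, since C1 carries the ester. H2O2 then cleaves the cyclic boronate.

**Step 4**
Reactants: **4**
Product: **5** allyl 5-methoxy-2,2,7-trimethyl-4H-1,3-benzodioxine-8-carboxylate
Conditions: 2,2-dimethoxypropane, CSA (cat.), CH2Cl2, rt→40 °C
Reagents that add atoms: 2,2-dimethoxypropane, COC(C)(C)OC (supplies the CMe2)
Why: acid-catalysed transketalisation of the o-hydroxybenzyl alcohol gives the six-membered acetonide (acetonide protection). This protects both the 2-OH and the CH2OH.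

**Step 5**
Reactants: **5**
Product: **6** 5-methoxy-2,2,7-trimethyl-4H-1,3-benzodioxine-8-carboxylic acid
Conditions: Pd(PPh3)4 (5 mol %), PhSiH3, CH2Cl2, rt
Reagents that add atoms: none
Why: Pd(0) forms a π-allyl species that is hydrosilylated to propene (Tsuji–Trost deallylation). This leaves the acetonide, the aryl ether and the benzylic C–O bonds untouched, and gives the free acid without acid or base.

**Step 6**
Reactants: **7** methyl 2,4-dihydroxy-3,6-dimethylbenzoate (atraric acid)
Product: **8** 2,4-dihydroxy-3,6-dimethylbenzoic acid
Conditions: KOH (aq), EtOH, reflux, 4 h; then 2 M HCl, 0 °C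
Reagents that add atoms: water/hydroxide, O
Why: saponification of the hindered ester via the phenoxide salt. Acidification is done cold to avoid decarboxylation of the β-resorcylic acid.

**Step 7**
Reactants: **8**
Product: **9** allyl 2,4-dihydroxy-3,6-dimethylbenzoate
Conditions: allyl bromide, NaHCO3, DMF, rt→40 °C
Reagents that add atoms: allyl bromide, C=CCBr
Why: as in step 1, chemoselective carboxylate O-allylation leaves both phenols free.

**Step 8**
Reactants: **6**, **9**
Product: **10** allyl ester of the acetonide-protected depside
Conditions: DCC, DMAP (cat.), CH2Cl2, 0 °C→rt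
Reagents that add atoms: none (DCC leaves as dicyclohexylurea)
Why: Steglich esterification. The 2-OH of 9 is H-bonded to the ester and flanked by a methyl, so only the 4-OH is acylated (chemoselective acylation). No stereocentre is involved.

**Step 9**
Reactants: **10**
Product: **11** depside acid with acetonide intact
Conditions: Pd(PPh3)4 (5 mol %), PhSiH3, CH2Cl2, rt
Reagents that add atoms: none
Why: neutral Pd-catalysed deallylation. It uses no nucleophilic amine that could aminolyse the aryl ester, and no hydrogenolysis that could reduce the benzylic C–O bonds.

**Step 10**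
Reactants: **11**
Product: **12** 3-α-hydroxybarbatic acid (target)
Conditions: AcOH/H2O/THF (3:1:1), 40 °C
Reagents that add atoms: water, O
Why: the aryl ketal is the most acid-labile group and is hydrolysed (acetal hydrolysis) to the phenol and CH2OH with loss of acetone. The depside ester and the methyl ether survive these mild conditions.

**Check performed:**
- The target SMILES was compared atom by atom with compound 12: ring A is 1-acyl, 2-OH, 3-CH2OH, 4-OMe, 6-Me, and ring B is 4-O-acyl, 3-Me, 6-Me, 2-OH, 1-COOH.
- The formulae balance through the route (C8H8O4 → … → C19H20O8).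
- The allyl, acetonide and aryl ester groups each survive the steps between their installation and removal.
- The target has no stereocentres.

## Compound list
| No. | Name | SMILES | Role |
|---|---|---|---|
| 1 | orsellinic acid | Cc1cc(O)cc(O)c1C(=O)O | starting material |
| 2 | allyl orsellinate | C=CCOC(=O)c1c(C)cc(O)cc1O | intermediate |
| 3 | allyl everninate | C=CCOC(=O)c1c(C)cc(OC)cc1O | intermediate |
| 4 | allyl 2-hydroxy-3-(hydroxymethyl)-4-methoxy-6-methylbenzoate | C=CCOC(=O)c1c(C)cc(OC)c(CO)c1O | intermediate |
| 5 | allyl 5-methoxy-2,2,7-trimethyl-4H-1,3-benzodioxine-8-carboxylate | C=CCOC(=O)c1c(C)cc(OC)c2COC(C)(C)Oc12 | intermediate |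
| 6 | 5-methoxy-2,2,7-trimethyl-4H-1,3-benzodioxine-8-carboxylic acid | OC(=O)c1c(C)cc(OC)c2COC(C)(C)Oc12 | intermediate |
| 7 | methyl 2,4-dihydroxy-3,6-dimethylbenzoate (atraric acid) | COC(=O)c1c(C)cc(O)c(C)c1O | starting material |
| 8 | 2,4-dihydroxy-3,6-dimethylbenzoic acid | OC(=O)c1c(C)cc(O)c(C)c1O | intermediate |
| 9 | allyl 2,4-dihydroxy-3,6-dimethylbenzoate | C=CCOC(=O)c1c(C)cc(O)c(C)c1O | intermediate |
| 10 | allyl ester of acetonide-protected depside | C=CCOC(=O)c1c(C)cc(OC(=O)c2c(C)cc(OC)c3COC(C)(C)Oc23)c(C)c1O | intermediate |
| 11 | acetonide-protected depside acid | OC(=O)c1c(C)cc(OC(=O)c2c(C)cc(OC)c3COC(C)(C)Oc23)c(C)c1O | intermediate |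
| 12 | 3-α-hydroxybarbatic acid (achiral) | COc1cc(C)c(C(=O)Oc2cc(C)c(C(=O)O)c(O)c2C)c(O)c1CO | target |

**Total steps:** 10. **Longest linear sequence:** 8 steps (1→2→3→4→5→10→11→12, i.e. steps 1–5, 8, 9, 10). The ring-B arm is 2 steps and joins at step 8.

## Three steps most likely to fail
1. **Step 3 (C3 hydroxymethylation).** C3 is flanked by OH and OMe, so yield and bis-addition are concerns. Fallback: Mg-phenoxide ortho-formylation (MgCl2, Et3N, (CH2O)n, MeCN, reflux) to the 3-formyl compound, then NaBH4 to give 4.
2. **Step 8 (hindered depside coupling).** Both partners are di-ortho-substituted, and N-acylurea formation is possible. Fallback: convert acid 6 to its acid chloride with Ghosez's reagent (neutral, so the acetonide survives), then acylate the sodium 4-phenoxide of 9 with no carbodiimide involved.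
3. **Step 10 (final acetonide hydrolysis).** The electron-rich 2,6-dioxygenated benzylic alcohol may ionise to an o-quinone methide or benzyl cation and give ethers or oligomers. Fallback: carry C3 as the aldehyde instead (formyl ring-A acid from the step-3 fallback, 2-OH as MOM ether). After coupling, deprotect and do a final chemoselective NaBH4 reduction to the CH2OH, so no acid-labile benzylic alcohol is present until the last step.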